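**Retrosynthetic overview**

1. Target 15 is the (3S,5R) syn-1,3-diol diacetate. The end game is acetylation of syn-diol 12, fluoride removal of the guaiacol TIPS ether and hydrogenolysis of the two catechol benzyl ethers.
2. Key disconnection C4–C5 by lithiation–borylation: the (−)-sparteine-lithiated benzoate 9 (C5–C7 and ring A) adds to the primary boron of the (R)-1,2-bis(boronic ester) 8 (C1–C4 and ring B). A 1,2-metallate shift and double C–B oxidation then give 12 in one flask.
3. Enabling feature: the open-chain C3(O)–C4H2–C5(O) unit. Both C–O bonds can be carried as C–B bonds, C4 is an unbranched methylene on boron that reacts ahead of the α-branched C3 boron, and C5 derives from an O–CH2 group whose enantiotopic protons s-BuLi/sparteine can distinguish.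
4. Fragments: benzoate 4 from dihydroconiferyl alcohol (2 steps); 8 from 3,4-bis(benzyloxy)benzyl chloride by allylation and platinum-catalysed enantioselective diboration, which sets C3.
5. Rings: none is formed. Ring A (guaiacyl) and ring B (catechol) come with the starting materials.

Key step: step 5

Remark: the target is read as (3S,5R), the syn-diol diacetate. The sense of induction of the platinum-catalysed diboration is assumed from 1-alkene precedent, so the ligand is specified by outcome: the enantiomer that gives (R)-8, whose oxidation would give the (S)-1,2-diol.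

**Route**

Step 1
Reactants: 1 dihydroconiferyl alcohol [4-(3-hydroxypropyl)-2-methoxyphenol]
Product: 3 3-[3-methoxy-4-(triisopropylsilyloxy)phenyl]propan-1-ol, via sodium phenoxide 2 (not isolated)
Conditions: NaH (1.0 equiv), THF, 0 °C; then TIPSCl (1.05 equiv), 0 °C to rt
Reagents that add atoms: triisopropylsilyl chloride, CC(C)[Si](Cl)(C(C)C)C(C)C
Why: The phenol (pKa about 10) is deprotonated in preference to the primary alcohol (pKa about 16), and the bulky silyl chloride reacts with the phenoxide but only sluggishly with a neutral alcohol (chemoselective O-silylation).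

Step 2
Reactants: 3 3-[3-methoxy-4-(triisopropylsilyloxy)phenyl]propan-1-ol
Product: 4 3-[3-methoxy-4-(triisopropylsilyloxy)phenyl]propyl 2,4,6-triisopropylbenzoate
Conditions: 2,4,6-triisopropylbenzoic acid, PPh3, DIAD, THF, 0 °C to rt
Reagents that add atoms: 2,4,6-triisopropylbenzoic acid, CC(C)c1cc(C(C)C)c(C(=O)O)c(C(C)C)c1
Why: Mitsunobu esterification of an unhindered primary alcohol gives the hindered benzoate, whose carbonyl resists attack by s-BuLi and directs α-lithiation.

Step 3
Reactants: 5 3,4-bis(benzyloxy)benzyl chloride; 6 allylmagnesium bromide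
Product: 7 4-[3,4-bis(benzyloxy)phenyl]but-1-ene
Conditions: THF, 0 °C to rt
Reagents that add atoms: none
Why: Coupling of an allyl Grignard reagent with an activated benzylic chloride (SN2-type alkylation) builds C1–C4 of the chain in one step.

Step 4
Reactants: 7 4-[3,4-bis(benzyloxy)phenyl]but-1-ene
Product: 8 (R)-2,2'-{4-[3,4-bis(benzyloxy)phenyl]butane-1,2-diyl}bis(4,4,5,5-tetramethyl-1,3,2-dioxaborolane)
Conditions: B2pin2 (1.05 equiv), Pt(dba)3 (1 mol%), TADDOL-derived phenylphosphonite ligand with 3,5-diisopropylphenyl groups (1.2 mol%, enantiomer as in the remark), THF, 60 °C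
Reagents that add atoms: bis(pinacolato)diboron, CC1(C)OB(OC1(C)C)B1OC(C)(C)C(C)(C)O1
Why: Platinum-catalysed enantioselective alkene 1,2-diboration: the B–B bond adds oxidatively to zerovalent platinum, and ligand-controlled face-selective insertion of the terminal alkene followed by reductive elimination sets the C3–B stereocentre; aryl benzyl ethers are inert.

Step 5
Reactants: 4 3-[3-methoxy-4-(triisopropylsilyloxy)phenyl]propyl 2,4,6-triisopropylbenzoate; 8 (R)-1,2-bis(boronic ester)
Product: 12 (3S,5R)-1-[3,4-bis(benzyloxy)phenyl]-7-[3-methoxy-4-(triisopropylsilyloxy)phenyl]heptane-3,5-diol, via lithiated benzoate 9 (not isolated), via boronate complex 10 (not isolated), via 1,3-bis(boronic ester) 11 (not isolated)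
Conditions: 4 (1.2 equiv), (−)-sparteine, s-BuLi, Et2O, −78 °C; then 8 (1.0 equiv), −78 °C, then 35 °C; then THF, 2 M aq. NaOH, 30% H2O2, 0 °C to rt
Reagents that add atoms: hydrogen peroxide, OO
Why: s-BuLi/(−)-sparteine removes the pro-S α-proton of the hindered benzoate (carbonyl-directed, reagent-controlled) to give the configurationally stable carbenoid 9, which is trapped with retention at the less hindered primary boron of 8 to give ate complex 10. On warming, the C4 methylene migrates from boron to C5 antiperiplanar to the departing triisopropylbenzoate (1,2-metallate rearrangement, inversion at C5), which forms the C4–C5 bond and turns the carbenoid configuration into the C5–B stereocentre of 11. The closest known reaction type is the lithiation–borylation (Matteson-type) homologation of boronic esters, including the primary-selective homologation of 1,2-bis(boronic esters) to 1,3-bis(boronic esters). No ring is closed; C5 is controlled by (−)-sparteine and the stereospecific retention/inversion sequence, and C3 is carried unchanged from 8 because its C–B bond takes no part. Oxidation in the same flask replaces both C–B bonds by C–O with retention, so the (3S,5R) syn-diol should result. The step needs site selectivity between the two borons, secured by the steric gap between CH2–B and the α-branched CH–B, and α-lithiation in preference to ring or benzylic metalation, secured by complex-induced proximity at the benzoate carbonyl at −78 °C and by the bulky silyl ether (a benzyl ether is avoided on this fragment for that reason).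

Step 6
Reactants: 12 (3S,5R)-diol
Product: 13 (3S,5R)-1-[3,4-bis(benzyloxy)phenyl]-7-[3-methoxy-4-(triisopropylsilyloxy)phenyl]heptane-3,5-diyl diacetate
Conditions: Ac2O, pyridine, DMAP (cat.), CH2Cl2, rt
Reagents that add atoms: acetic anhydride, CC(=O)OC(C)=O
Why: DMAP-catalysed acylation of both secondary alcohols breaks no bond at a stereocentre, so configuration is retained, and all three phenols are still masked.

Step 7
Reactants: 13 silyl-protected diacetate
Product: 14 (3S,5R)-1-[3,4-bis(benzyloxy)phenyl]-7-(4-hydroxy-3-methoxyphenyl)heptane-3,5-diyl diacetate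
Conditions: TBAF (1.1 equiv), AcOH (1.2 equiv), THF, 0 °C
Reagents that add atoms: none
Why: Fluoride cleaves the aryl Si–O bond (fluoride-mediated desilylation), and acetic acid buffers the phenoxide so that the alkyl acetates are neither cleaved nor transferred.

Step 8
Reactants: 14 dibenzyl-protected diacetate
Product: 15 (3S,5R)-1-(3,4-dihydroxyphenyl)-7-(4-hydroxy-3-methoxyphenyl)heptane-3,5-diyl diacetate (target)
Conditions: H2 (1 atm), 10% Pd/C, EtOAc, rt
Reagents that add atoms: none
Why: Catalytic hydrogenolysis removes the two aryl benzyl ethers under neutral conditions; the acetates and the non-oxygenated benzylic CH2 groups are untouched, and no base is present that could move an acetyl group onto the free catechol.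

**Compound list**

1 | dihydroconiferyl alcohol, 4-(3-hydroxypropyl)-2-methoxyphenol | COc1cc(CCCO)ccc1O | starting material
2 | sodium 4-(3-hydroxypropyl)-2-methoxyphenolate | COc1cc(CCCO)ccc1[O-].[Na+] | intermediate
3 | 3-[3-methoxy-4-(triisopropylsilyloxy)phenyl]propan-1-ol | COc1cc(CCCO)ccc1O[Si](C(C)C)(C(C)C)C(C)C | intermediate
4 | 3-[3-methoxy-4-(triisopropylsilyloxy)phenyl]propyl 2,4,6-triisopropylbenzoate | COc1cc(CCCOC(=O)c2c(C(C)C)cc(C(C)C)cc2C(C)C)ccc1O[Si](C(C)C)(C(C)C)C(C)C | intermediate
5 | 3,4-bis(benzyloxy)benzyl chloride | ClCc1ccc(OCc2ccccc2)c(OCc2ccccc2)c1 | starting material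
6 | allylmagnesium bromide | C=CC[Mg]Br | starting material
7 | 4-[3,4-bis(benzyloxy)phenyl]but-1-ene | C=CCCc1ccc(OCc2ccccc2)c(OCc2ccccc2)c1 | intermediate
8 | (R)-2,2'-{4-[3,4-bis(benzyloxy)phenyl]butane-1,2-diyl}bis(4,4,5,5-tetramethyl-1,3,2-dioxaborolane) | CC1(C)OB(C[C@H](CCc2ccc(OCc3ccccc3)c(OCc3ccccc3)c2)B2OC(C)(C)C(C)(C)O2)OC1(C)C | intermediate
9 | (S)-1-lithio-3-[3-methoxy-4-(triisopropylsilyloxy)phenyl]propyl 2,4,6-triisopropylbenzoate, as its (−)-sparteine complex | COc1cc(CC[C@@H](OC(=O)c2c(C(C)C)cc(C(C)C)cc2C(C)C)[Li])ccc1O[Si](C(C)C)(C(C)C)C(C)C | intermediate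
10 | lithium boronate (ate) complex of 9 at the primary boron of 8; C5 is (S) and bears the benzoate, C3 is unchanged | COc1cc(CC[C@@H](OC(=O)c2c(C(C)C)cc(C(C)C)cc2C(C)C)[B-]2(C[C@H](CCc3ccc(OCc4ccccc4)c(OCc4ccccc4)c3)B3OC(C)(C)C(C)(C)O3)OC(C)(C)C(C)(C)O2)ccc1O[Si](C(C)C)(C(C)C)C(C)C.[Li+] | intermediate
11 | 2,2'-{(3S,5R)-1-[3,4-bis(benzyloxy)phenyl]-7-[3-methoxy-4-(triisopropylsilyloxy)phenyl]heptane-3,5-diyl}bis(4,4,5,5-tetramethyl-1,3,2-dioxaborolane) | COc1cc(CC[C@H](C[C@H](CCc2ccc(OCc3ccccc3)c(OCc3ccccc3)c2)B2OC(C)(C)C(C)(C)O2)B2OC(C)(C)C(C)(C)O2)ccc1O[Si](C(C)C)(C(C)C)C(C)C | intermediate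
12 | (3S,5R)-1-[3,4-bis(benzyloxy)phenyl]-7-[3-methoxy-4-(triisopropylsilyloxy)phenyl]heptane-3,5-diol | COc1cc(CC[C@H](C[C@H](CCc2ccc(OCc3ccccc3)c(OCc3ccccc3)c2)O)O)ccc1O[Si](C(C)C)(C(C)C)C(C)C | intermediate
13 | (3S,5R)-1-[3,4-bis(benzyloxy)phenyl]-7-[3-methoxy-4-(triisopropylsilyloxy)phenyl]heptane-3,5-diyl diacetate | COc1cc(CC[C@H](C[C@H](CCc2ccc(OCc3ccccc3)c(OCc3ccccc3)c2)OC(C)=O)OC(C)=O)ccc1O[Si](C(C)C)(C(C)C)C(C)C | intermediate
14 | (3S,5R)-1-[3,4-bis(benzyloxy)phenyl]-7-(4-hydroxy-3-methoxyphenyl)heptane-3,5-diyl diacetate | COc1cc(CC[C@H](C[C@H](CCc2ccc(OCc3ccccc3)c(OCc3ccccc3)c2)OC(C)=O)OC(C)=O)ccc1O | intermediate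
15 | (3S,5R)-1-(3,4-dihydroxyphenyl)-7-(4-hydroxy-3-methoxyphenyl)heptane-3,5-diyl diacetate | COc1cc(CC[C@H](C[C@H](CCc2ccc(O)c(O)c2)OC(C)=O)OC(C)=O)ccc1O | target

**Step count**

Total: 8 steps. Longest linear sequence: 6 steps (steps 1, 2, 5, 6, 7, 8 from 1; equally steps 3, 4, 5, 6, 7, 8 from 5).

**Steps most likely to fail, with fallbacks**

Step 5. The lithiated benzoate may not discriminate cleanly between the two boron atoms of 8, the ate complex may revert instead of rearranging, or ring metalation of the electron-rich arene may compete with α-lithiation. The fallback forms the same C4–C5 bond with reversed polarity and sets out from 8 and 3, returning at 12. Oxidation of 8 (NaOH, H2O2) gives (S)-4-[3,4-bis(benzyloxy)phenyl]butane-1,2-diol F1. Selective primary sulfonylation (TsCl, Et3N, cat. Bu2SnO) gives the monotosylate F2, which K2CO3 in MeOH closes to (S)-2-{2-[3,4-bis(benzyloxy)phenyl]ethyl}oxirane F3 without touching the C3–O bond. Alcohol 3 is oxidised with Dess–Martin periodinane to 3-[3-methoxy-4-(triisopropylsilyloxy)phenyl]propanal F4, which propane-1,3-dithiol and BF3·OEt2 convert into the 2-substituted 1,3-dithiane F5. Deprotonation (t-BuLi, THF/HMPA, −78 °C) gives the 2-lithio-1,3-dithiane F6, which opens F3 at its terminal carbon (C4) to give the hydroxy dithiane F7. Dithiane hydrolysis (MeI, CaCO3, aqueous MeCN) gives the (S)-β-hydroxy ketone F8. Chelation-controlled syn reduction (Et2BOMe, NaBH4, THF/MeOH, −78 °C; Narasaka–Prasad reduction) should set C5 from the C3 hydroxyl and give 12.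

Step 4. Facial discrimination in the alkene insertion may be insufficient, or turnover may be slow. The fallback installs the two borons one at a time, setting out from 7 and returning at 8. Cross-metathesis of 7 with vinylboronic acid pinacol ester (second-generation Grubbs catalyst, CH2Cl2, 40 °C) gives the (E)-alkenylboronate F9. Enantioselective copper-catalysed boron–copper addition and protonation (CuCl, chiral N-heterocyclic carbene ligand chosen for the (R)-product, NaOt-Bu, B2pin2, MeOH, THF) should place the new boron at C3 and the copper, then hydrogen, at the boron-bearing C4, giving 8.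

Step 1. Silyl transfer to the aliphatic hydroxyl through proton exchange between phenoxide and alcohol may give mixtures. The fallback reverses the order of events, setting out from 1 and returning at 4. Mitsunobu esterification of 1 with 2,4,6-triisopropylbenzoic acid (PPh3, DIAD, THF) engages only the aliphatic hydroxyl, because the carboxylic acid is the sole pronucleophile acidic enough to react, and gives the phenolic benzoate F10. Silylation of its single remaining hydroxyl (TIPSCl, imidazole, DMF) gives 4.

**Further compounds**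

F1 | step 5 | (S)-4-[3,4-bis(benzyloxy)phenyl]butane-1,2-diol | OC[C@H](CCc1ccc(OCc2ccccc2)c(OCc2ccccc2)c1)O
F2 | step 5 | (S)-4-[3,4-bis(benzyloxy)phenyl]-2-hydroxybutyl 4-methylbenzenesulfonate | Cc1ccc(cc1)S(=O)(=O)OC[C@H](CCc1ccc(OCc2ccccc2)c(OCc2ccccc2)c1)O
F3 | step 5 | (S)-2-{2-[3,4-bis(benzyloxy)phenyl]ethyl}oxirane | C1[C@H](CCc2ccc(OCc3ccccc3)c(OCc3ccccc3)c2)O1
F4 | step 5 | 3-[3-methoxy-4-(triisopropylsilyloxy)phenyl]propanal | COc1cc(CCC=O)ccc1O[Si](C(C)C)(C(C)C)C(C)C
F5 | step 5 | 2-{2-[3-methoxy-4-(triisopropylsilyloxy)phenyl]ethyl}-1,3-dithiane | COc1cc(CCC2SCCCS2)ccc1O[Si](C(C)C)(C(C)C)C(C)C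
F6 | step 5 | 2-lithio-2-{2-[3-methoxy-4-(triisopropylsilyloxy)phenyl]ethyl}-1,3-dithiane | [Li]C1(CCc2ccc(O[Si](C(C)C)(C(C)C)C(C)C)c(OC)c2)SCCCS1
F7 | step 5 | (S)-4-[3,4-bis(benzyloxy)phenyl]-1-(2-{2-[3-methoxy-4-(triisopropylsilyloxy)phenyl]ethyl}-1,3-dithian-2-yl)butan-2-ol | COc1cc(CCC2(C[C@H](CCc3ccc(OCc4ccccc4)c(OCc4ccccc4)c3)O)SCCCS2)ccc1O[Si](C(C)C)(C(C)C)C(C)C
F8 | step 5 | (S)-7-[3,4-bis(benzyloxy)phenyl]-5-hydroxy-1-[3-methoxy-4-(triisopropylsilyloxy)phenyl]heptan-3-one | COc1cc(CCC(=O)C[C@H](CCc2ccc(OCc3ccccc3)c(OCc3ccccc3)c2)O)ccc1O[Si](C(C)C)(C(C)C)C(C)C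
F9 | step 4 | (E)-2-{4-[3,4-bis(benzyloxy)phenyl]but-1-en-1-yl}-4,4,5,5-tetramethyl-1,3,2-dioxaborolane | CC1(C)OB(/C=C/CCc2ccc(OCc3ccccc3)c(OCc3ccccc3)c2)OC1(C)C
F10 | step 1 | 3-(4-hydroxy-3-methoxyphenyl)propyl 2,4,6-triisopropylbenzoate | COc1cc(CCCOC(=O)c2c(C(C)C)cc(C(C)C)cc2C(C)C)ccc1O
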